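**Strategy.** Icetexane numbering: ring A is C1–C5 plus C10, the seven-membered ring B is C5–C10 plus C20, ring C is C8, C9 and C11–C14. The route rests on the 1,4-relationship between the tertiary C10–O bond and the ketal carbon C7 inside the bridging oxolane (O, C7, C6, C5, C10), the retron of a homo-conjugate hydration of a cyclopropyl ketone. The precursor is an enantioenriched cyclopropa-fused tetralone in which C6 is bonded to C5 and to C10. Acid-promoted cleavage of C6–C10 in one operation enlarges the cyclopropane to the hemiketal oxolane, enlarges the six-membered ketone ring to ring B, and sets C10 and C7 from C5.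

Key step: step 10

Remark: from compound 16 on, atoms carry the icetexane labels defined above.
Assumption: NBS attacks 4 at the open position para to the flanked 2-methoxy group (the later C8), as in other 1,2,4-trimethoxybenzenes.
Assumption: the (S,S)-ligand in step 9 is taken to give the (5S,6R,10S)-cyclopropane; if the sense of induction is opposite, the mirror-image ligand is used and nothing else changes.

**Step 1**
Reactants: 1 1,2,4-trimethoxybenzene
Product: 3 2-(2,3,6-trimethoxyphenyl)propan-2-ol, via aryllithium 2 (not isolated)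
Conditions: n-BuLi, THF, 0 °C → rt; acetone, −78 °C → rt; aqueous work-up
Reagents that add atoms: acetone, CC(=O)C
Why: Directed ortho-lithiation takes the position flanked by two methoxy groups, and the aryllithium adds 1,2 to acetone.

**Step 2**
Reactants: 3 2-(2,3,6-trimethoxyphenyl)propan-2-ol
Product: 4 1,2,4-trimethoxy-3-(propan-2-yl)benzene
Conditions: Et3SiH, CF3CO2H, CH2Cl2, 0 °C → rt
Reagents that add atoms: none
Why: Ionic hydrogenation, in which the benzylic cation stabilised by two ortho methoxy groups is reduced by hydride transfer from the silane.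

**Step 3**
Reactants: 4 1,2,4-trimethoxy-3-(propan-2-yl)benzene
Product: 5 1-bromo-2,4,5-trimethoxy-3-(propan-2-yl)benzene
Conditions: NBS, MeCN, 0 °C → rt, dark
Reagents that add atoms: N-bromosuccinimide, O=C1CCC(=O)N1Br
Why: Electrophilic aromatic bromination should take the open position para to a methoxy group (the later C8), the more electron-rich of the two free sites.

**Step 4**
Reactants: 5 1-bromo-2,4,5-trimethoxy-3-(propan-2-yl)benzene
Product: 6 1-bromo-2-(bromomethyl)-3,4,6-trimethoxy-5-(propan-2-yl)benzene
Conditions: (CH2O)n, HBr (33 % in AcOH), AcOH, 50 °C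
Reagents that add atoms: formaldehyde (as paraformaldehyde), C=O; hydrogen bromide, Br
Why: Bromomethylation (Blanc-type electrophilic substitution) can only take the last free ring position, which is ortho to a methoxy group and para to the isopropyl group.

**Step 5**
Reactants: 7 3-methylcyclohex-2-en-1-one
Product: 9 3,3-dimethylcyclohex-1-en-1-yl trifluoromethanesulfonate, via magnesium enolate 8 (not isolated)
Conditions: MeMgBr, CuBr·SMe2 (5 mol %), THF, −40 °C; PhNTf2, DMPU, −40 °C → rt
Reagents that add atoms: methylmagnesium bromide, C[Mg]Br; N-phenylbis(trifluoromethanesulfonimide), O=S(=O)(N(c1ccccc1)S(=O)(=O)C(F)(F)F)C(F)(F)F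
Why: Copper-catalysed conjugate addition gives the enolate regiospecifically on the side of the new quaternary carbon, and O-sulfonylation fixes the later C10=C5 double bond as the enol triflate.

**Step 6**
Reactants: 6 1-bromo-2-(bromomethyl)-3,4,6-trimethoxy-5-(propan-2-yl)benzene and 9 3,3-dimethylcyclohex-1-en-1-yl trifluoromethanesulfonate
Product: 11 1-bromo-2-[(3,3-dimethylcyclohex-1-en-1-yl)methyl]-3,4,6-trimethoxy-5-(propan-2-yl)benzene, via benzylzinc bromide 10 (not isolated)
Conditions: Zn dust, LiCl, THF, 0 → 25 °C; then 9, Pd(PPh3)4 (5 mol %), THF, 50 °C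
Reagents that add atoms: none
Why: Negishi coupling, in which zinc inserts only into the benzylic C–Br bond and the catalyst adds to the alkenyl triflate far faster than to the hindered, electron-rich aryl bromide.

**Step 7**
Reactants: 11 1-bromo-2-[(3,3-dimethylcyclohex-1-en-1-yl)methyl]-3,4,6-trimethoxy-5-(propan-2-yl)benzene
Product: 13 2-[(3,3-dimethylcyclohex-1-en-1-yl)methyl]-3,4,6-trimethoxy-5-(propan-2-yl)benzoic acid, via aryllithium 12 (not isolated)
Conditions: n-BuLi, THF, −78 °C; CO2 (g), −78 °C → rt; 1 M HCl
Reagents that add atoms: carbon dioxide, O=C=O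
Why: Bromine–lithium exchange at −78 °C outpaces deprotonation of the benzylic-allylic CH2, and the aryllithium is carboxylated.

**Step 8**
Reactants: 13 2-[(3,3-dimethylcyclohex-1-en-1-yl)methyl]-3,4,6-trimethoxy-5-(propan-2-yl)benzoic acid
Product: 15 2-diazo-1-{2-[(3,3-dimethylcyclohex-1-en-1-yl)methyl]-3,4,6-trimethoxy-5-(propan-2-yl)phenyl}ethan-1-one, via acid chloride 14 (not isolated)
Conditions: 1-chloro-N,N,2-trimethylprop-1-en-1-amine, CH2Cl2, 0 °C → rt; CH2N2 (3 equiv), Et2O, 0 °C
Reagents that add atoms: diazomethane, C=[N+]=[N-]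
Why: Neutral acid chloride formation (no HCl to add to the alkene) followed by acylation of diazomethane, the first stage of the Arndt–Eistert sequence, gives the diazomethyl ketone.

**Step 9**
Reactants: 15 2-diazo-1-{2-[(3,3-dimethylcyclohex-1-en-1-yl)methyl]-3,4,6-trimethoxy-5-(propan-2-yl)phenyl}ethan-1-one
Product: 16 (5S,6R,10S)-cyclopropa-fused trimethoxy tetralone
Conditions: Cu(MeCN)4PF6 (5 mol %), 2,2'-isopropylidenebis[(4S)-4-tert-butyl-2-oxazoline] (6 mol %), CH2Cl2, 40 °C, slow addition of 15
Reagents that add atoms: none
Why: Catalytic asymmetric intramolecular cyclopropanation of an α-diazo ketone by a bis(oxazoline)–copper carbene closes the six-membered ketone ring onto the trisubstituted alkene; concerted syn addition enforces the cis fusions at C5, C6 and C10, and the ligand selects the alkene face and so the absolute configuration.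

**Step 10**
Reactants: 16 (5S,6R,10S)-cyclopropa-fused trimethoxy tetralone
Product: 18 (5S,7S,10S)-trimethoxyarene hemiketal, via hydroxy ketone 17 (not isolated)
Conditions: TfOH (20 mol %), H2O (20 equiv), (CF3)2CHOH, 0 °C → rt
Reagents that add atoms: water, O
Why: Protonation of the C7 carbonyl makes the cyclopropane a homo-Michael acceptor, and the C6–C10 bond breaks because only this cleavage gives a tertiary cation (C6–C5 would give a secondary cation next to the quaternary C4), which converts the six-membered ketone ring into the seven-membered ring B as an enol/C10 cation pair that ketonises and takes up water to give 17. The closest known reaction type is the Brønsted-acid-catalysed homo-conjugate addition of oxygen nucleophiles to aryl cyclopropyl ketones in fluorinated alcohols, here in its Cloke–Wilson-type outcome as a 2-hydroxyoxolane. The oxolane closes transannularly by 5-exo-trig addition of the C10 hydroxyl to the C7 carbonyl, which at the same time closes the six-membered O–C7–C8–C9–C20–C10 ring of the oxabicyclo[3.2.1]octane. C10 is controlled by C5: only a C10–O bond cis to the C5–C6 bond can reach C7, so this epimer should be withdrawn as the bridged hemiketal while the trans hydroxy ketone and the C1(10) and C10(20) alkenes re-ionise under the conditions, and C7 is then dictated by the bicycle (hydroxyl exo). The step needs C5 to keep its configuration, and loss of H5 from the cation is disfavoured because the C5–C6 bond, not C5–H, lies parallel to the empty orbital at C10 in the conformer left by ring opening and needed for ring closure; catalytic acid, low temperature and short contact time support this. The hexasubstituted arene leaves no site for Friedel–Crafts capture of the cation.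

**Step 11**
Reactants: 18 (5S,7S,10S)-trimethoxyarene hemiketal
Product: 19 komaroviquinone
Conditions: (NH4)2Ce(NO3)6 (2.5 equiv), MeCN–H2O 2:1, 0 °C
Reagents that add atoms: water, O
Why: Oxidative demethylation of the para-related C11 and C14 methoxy groups by tetravalent cerium should give the 12-methoxy-1,4-quinone, while the bridged hemiketal, which cannot ionise at its bridgehead, and all three stereocentres stay untouched.

**Compound list**

1 | 1,2,4-trimethoxybenzene | COc1ccc(OC)c(OC)c1 | starting material
2 | (2,3,6-trimethoxyphenyl)lithium | [Li]c1c(OC)ccc(OC)c1OC | intermediate (not isolated)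
3 | 2-(2,3,6-trimethoxyphenyl)propan-2-ol | COc1ccc(OC)c(C(C)(C)O)c1OC | intermediate
4 | 1,2,4-trimethoxy-3-(propan-2-yl)benzene | COc1ccc(OC)c(C(C)C)c1OC | intermediate
5 | 1-bromo-2,4,5-trimethoxy-3-(propan-2-yl)benzene | COc1cc(Br)c(OC)c(C(C)C)c1OC | intermediate
6 | 1-bromo-2-(bromomethyl)-3,4,6-trimethoxy-5-(propan-2-yl)benzene | COc1c(C(C)C)c(OC)c(Br)c(CBr)c1OC | intermediate
7 | 3-methylcyclohex-2-en-1-one | CC1=CC(=O)CCC1 | starting material
8 | bromomagnesium 3,3-dimethylcyclohex-1-en-1-olate | CC1(C)CCCC(O[Mg]Br)=C1 | intermediate (not isolated)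
9 | 3,3-dimethylcyclohex-1-en-1-yl trifluoromethanesulfonate | CC1(C)CCCC(OS(=O)(=O)C(F)(F)F)=C1 | intermediate
10 | [2-bromo-3,5,6-trimethoxy-4-(propan-2-yl)benzyl]zinc bromide | COc1c(C(C)C)c(OC)c(Br)c(C[Zn]Br)c1OC | intermediate (not isolated)
11 | 1-bromo-2-[(3,3-dimethylcyclohex-1-en-1-yl)methyl]-3,4,6-trimethoxy-5-(propan-2-yl)benzene | COc1c(C(C)C)c(OC)c(Br)c(CC2=CC(C)(C)CCC2)c1OC | intermediate
12 | {2-[(3,3-dimethylcyclohex-1-en-1-yl)methyl]-3,4,6-trimethoxy-5-(propan-2-yl)phenyl}lithium | COc1c(C(C)C)c(OC)c([Li])c(CC2=CC(C)(C)CCC2)c1OC | intermediate (not isolated)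
13 | 2-[(3,3-dimethylcyclohex-1-en-1-yl)methyl]-3,4,6-trimethoxy-5-(propan-2-yl)benzoic acid | COc1c(C(C)C)c(OC)c(C(=O)O)c(CC2=CC(C)(C)CCC2)c1OC | intermediate
14 | 2-[(3,3-dimethylcyclohex-1-en-1-yl)methyl]-3,4,6-trimethoxy-5-(propan-2-yl)benzoyl chloride | COc1c(C(C)C)c(OC)c(C(Cl)=O)c(CC2=CC(C)(C)CCC2)c1OC | intermediate (not isolated)
15 | 2-diazo-1-{2-[(3,3-dimethylcyclohex-1-en-1-yl)methyl]-3,4,6-trimethoxy-5-(propan-2-yl)phenyl}ethan-1-one | COc1c(C(C)C)c(OC)c(C(=O)C=[N+]=[N-])c(CC2=CC(C)(C)CCC2)c1OC | intermediate
16 | (5S,6R,10S)-cyclopropa-fused tetralone: 11,12,14-trimethoxy-13-isopropyl-α-tetralone ring (C7=O, C8, C9, C20H2, C10, C6H) fused at C6–C10 to a cyclopropane (C5, C6, C10), which is cis-fused at C5–C10 to the 4,4-dimethylcyclohexane ring A; C7 and C20 lie on the cyclopropane face opposite to ring A | COc1c(C(C)C)c(OC)c2c(c1OC)C[C@@]34CCCC(C)(C)[C@@H]3[C@H]4C2=O | intermediate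
17 | (5S,10S)-10-hydroxy-11,12,14-trimethoxy-9(10→20)abeo-abieta-8,11,13-trien-7-one (tertiary C10 hydroxyl cis to the C5–C6 bond) | COc1c(C(C)C)c(OC)c2c(c1OC)C[C@@]3(O)CCCC(C)(C)[C@@H]3CC2=O | intermediate (not isolated)
18 | (5S,7S,10S)-7,10-epoxy-11,12,14-trimethoxy-9(10→20)abeo-abieta-8,11,13-trien-7-ol (trimethoxyarene hemiketal) | COc1c(C(C)C)c(OC)c2c(c1OC)C[C@@]34CCCC(C)(C)[C@@H]3C[C@]2(O)O4 | intermediate
19 | komaroviquinone, (5S,7S,10S)-7,10-epoxy-7-hydroxy-12-methoxy-9(10→20)abeo-abieta-8,12-diene-11,14-dione | COC1=C(C(C)C)C(=O)C2=C(C[C@@]34CCCC(C)(C)[C@@H]3C[C@]2(O)O4)C1=O | target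

**Totals.** 11 steps in all. The longest linear sequence is 10 steps (steps 1–4 and 6–11, from 1); step 5 is a one-step side branch.

**Steps most likely to fail**

Step 10. The C10 cation may be diverted to alkenes faster than it is captured on the face cis to C6, and reversible protonation in the acidic medium may erode the configuration at C5. The fallback sets out from 16 and comes back at 18 by separating C–C cleavage from C–O formation. Iodotrimethylsilane in CH2Cl2 at −78 °C opens 16 by attack of iodide on C10 to the silyl enol ether iodide F1, and aqueous work-up gives the tertiary iodo ketone F2 (drawn as the product of backside attack; its C10 configuration is of no consequence). Ionisation of F2 with AgOCOCF3 in aqueous acetone buffered with NaHCO3 at 0 °C should then deliver 18 under non-acidic, kinetically controlled conditions, in which an alkene once formed cannot be re-protonated and C5 is safe.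

Step 9. Facial discrimination in the carbene transfer may be insufficient, or the carbene may be diverted to an oxonium ylide with the neighbouring methoxy group. The fallback sets out from 15 and comes back at 16. Cyclopropanation with the achiral catalyst Rh2(OAc)4 in CH2Cl2 gives 16 together with its mirror image, the (5R,6S,10R)-cyclopropyl ketone F3. The two are separated by preparative chromatography on a chiral stationary phase, and F3 is discarded.

Step 4. The last ring position, flanked by bromine and methoxy, may react sluggishly, so that hot HBr begins to cleave the aryl methyl ethers. The fallback sets out from 5 and comes back at 6. Rieche formylation of 5 (Cl2CHOMe, TiCl4, CH2Cl2, −20 °C) gives the aldehyde F4, reduction with NaBH4 in MeOH gives the benzylic alcohol F5, and PBr3 in CH2Cl2 at 0 °C gives 6.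

**Further compounds**

F1 | step 10 | (5S,10R)-10-iodo silyl enol ether of the ring-expanded ketone (C7–OSiMe3, C6=C7) | COc1c(C(C)C)c(OC)c2c(c1OC)C[C@]3(I)CCCC(C)(C)[C@@H]3C=C2O[Si](C)(C)C
F2 | step 10 | (5S,10R)-10-iodo-11,12,14-trimethoxy-9(10→20)abeo-abieta-8,11,13-trien-7-one | COc1c(C(C)C)c(OC)c2c(c1OC)C[C@]3(I)CCCC(C)(C)[C@@H]3CC2=O
F3 | step 9 | (5R,6S,10R)-cyclopropa-fused tetralone, mirror image of 16 | COc1c(C(C)C)c(OC)c2c(c1OC)C[C@]34CCCC(C)(C)[C@H]3[C@@H]4C2=O
F4 | step 4 | 2-bromo-3,5,6-trimethoxy-4-(propan-2-yl)benzaldehyde | COc1c(C(C)C)c(OC)c(Br)c(C=O)c1OC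
F5 | step 4 | [2-bromo-3,5,6-trimethoxy-4-(propan-2-yl)phenyl]methanol | COc1c(C(C)C)c(OC)c(Br)c(CO)c1OC
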